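The earlier runs and the new flask are simulated with made-up constants.

At late times the winter run loses ring, from 36.6% at 1.00 h to 17.7% at 8.00 h, so a final figure in that run lies under an earlier level. The noon run reads 24.4% near its top and the summer run 20.4%, both at −25 °C, so the noon run, with the smaller charge, reads the higher percentage of what was charged.

| flask | starting material | activator | temperature | remark | time |
|---|---|---|---|---|---|
| summer | 0.23 M | 0.242 M | −25 °C | run made earlier |  |
| winter | 0.12 M | 0.242 M | −14 °C | run made earlier |  |
| noon | 0.17 M | 0.242 M | −25 °C | run made earlier |  |
| dawn | 0.23 M | 0.12 M | −14 °C | run made earlier |  |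
| west | 0.23 M | 0.242 M (fed, over 3.0 h) | −20 °C | all else is in the flask from the start; the feed brings no volume worth counting | 8.0 h |
| east | 0.23 M | 0.242 M |  | everything together at the start at −40 °C, warmed to −20 °C at 3.0 h | 8.0 h |
| north-west | 0.23 M (fed, over 3.0 h) | 0.242 M | −20 °C | all else is in the flask from the start; the feed brings no volume worth counting | 8.0 h |
| north-east | 0.23 M (fed, over 3.0 h) | 0.242 M |  | the addition at −40 °C, then warmed to −20 °C; the feed brings no volume worth counting | 8.0 h |
| north | 0.23 M | 0.242 M | −20 °C | everything together at the start | 8.0 h |

| run | time / h | ring / % |
|---|---|---|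
| summer | 0.250 | 8.8 |
| summer | 0.667 | 15.6 |
| summer | 1.33 | 19.5 |
| summer | 2.00 | 20.4 |
| summer | 3.00 | 16.2 |
| summer | 4.00 | 16.5 |
| summer | 5.00 | 19.2 |
| winter | 1.00 | 36.6 |
| winter | 2.50 | 32.5 |
| winter | 3.00 | 30.5 |
| winter | 5.00 | 23.8 |
| winter | 6.00 | 20.3 |
| winter | 8.00 | 17.7 |
| noon | 0.417 | 16.6 |
| noon | 1.33 | 23.5 |
| noon | 2.50 | 24.3 |
| noon | 3.00 | 24.4 |
| noon | 5.00 | 21.3 |
| noon | 6.00 | 22.5 |
| noon | 8.00 | 23.6 |
| dawn | 1.50 | 11.3 |
| dawn | 3.00 | 12.1 |
| dawn | 5.00 | 7.6 |
| dawn | 6.00 | 7.6 |
| dawn | 8.00 | 4.6 |

(each reading ± 1 percentage point)

* the flask with the highest amount of ring, in percent of the starting material charged ("all alike" if they lie within 1.5 percentage points) (west / east / north-west / north-east / north / all alike)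
* final ring, as a percentage of the starting material charged, in west
* final ring, as a percentage of the starting material charged, in east
* final ring, as a percentage of the starting material charged, in north-west
* final ring, as a percentage of the starting material charged, in north-east
* final ring, as a percentage of the starting material charged, in north

- percentages count the starting material that a species holds: one open dimer counts as two
- what may be going on: starting material + activator -> activated form; activated form -> ring; starting material + activated form -> open dimer; ring <-> isomer of the product; ring -> over-reaction product

Starting material and activator give the activated form. That form closes to ring, or takes a second starting material into open dimer. Ring then exchanges with isomer of the product and passes on to over-reaction product.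

Counting gives the scale. 0.115 M of activator clears the charge if every activated form ends as open dimer; this is the clearing dose. All-dimer is the zero of the scale.

In west, activator enters at 0.0807 M h⁻¹. On that zero case, c(starting material) starts down at 0.161 M h⁻¹. It runs straight to a knee at 1.43 h, inside the feed, and then lies at zero. After the knee, fed activator stays unused, and c(activator) climbs to a level of 52.5% of its charge. The all-ring end of the scale leaves 4.96%. Each ring costs one activator for one starting material, so once starting material is cleared, c(activator) in west lies between these marks.

The forecast names north-west, with west 18.5%, east 13%, north-west 37%, north-east 20% and north 18%. Its note says “Feeding activator does not lower SM much”. The knee reckoning differs on that point.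

The flasks give north-west as the highest: west 11.7%, east 13.8%, north-west 35.2%, north-east 17.0%, north 16.2%. West stands 6.8 percentage points under the forecast.

    starting material + activator → activated form (k = 0.0130 M⁻¹ s⁻¹, Ea = 42.0 kJ mol⁻¹)
    activated form → ring (k = 9.70 × 10⁻⁴ s⁻¹, Ea = 73.0 kJ mol⁻¹)
    starting material + activated form → open dimer (k = 0.0290 M⁻¹ s⁻¹, Ea = 40.0 kJ mol⁻¹)
    ring ⇌ isomer of the product (K = 0.480, k = 2.70 × 10⁻⁴ s⁻¹, Ea = 77.0 kJ mol⁻¹, ΔH = −20.0 kJ mol⁻¹)
    ring → over-reaction product (k = 1.40 × 10⁻⁵ s⁻¹, Ea = 89.0 kJ mol⁻¹)
    (constants at −20 °C)

West ends with activator at 42.2%, below the mark of 52.5%. That places 21.7% of the charge on the ring way, beside 78.3% in open dimer. The gap of 24 points between north-west and west shrinks to 0.084 points without the dimer step and to 0.15 points without the way back from isomer of the product to ring; these two act together. The neighbour of west with 0.92 M starting material has a clearing dose of 0.460 M, above its activator. Activator, the limiting reagent there, falls to 0%. The all-dimer mark leaves 47.4% of the starting material, and the flask holds 48.7%.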